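The data were computed for substances that don't exist, noise included.

Two amounts and one order are asked, and I want them from a single quantity.

| flask | left-handed substrate | right-handed substrate | coupling partner | remark | time |
|---|---|---|---|---|---|
| Monday's | 0.067 M | 0.067 M | 0.22 M | run made earlier |  |
| Wednesday's | 0.20 M | 0.20 M | 0.22 M | run made earlier |  |
| dusk | 0.10 M | 0.10 M | 0.400 M |  | 3.0 h |
| dawn | 0.10 M | 0.10 M | 0.600 M |  | 3.0 h |
| spring | 0.10 M | 0.10 M | 0.220 M |  | 3.0 h |
| winter | 0.10 M | 0.10 M | 0.0600 M |  | 3.0 h |
| midnight | 0.10 M | 0.10 M | 0.150 M |  | 3.0 h |
| autumn | 0.10 M | 0.10 M | 0.120 M |  | 3.0 h |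

| run | time / min | left-handed product / % | left-handed substrate / % |
|---|---|---|---|
| Monday's | 20.0 | 5.3 | 42.8 |
| Monday's | 40.0 | 8.0 | 42.1 |
| Monday's | 50.0 | 13.4 | 40.4 |
| Monday's | 80.0 | 17.4 | 35.6 |
| Monday's | 90.0 | 20.4 | 33.1 |
| Monday's | 120 | 22.0 | 31.0 |
| Wednesday's | 8.00 | 1.9 | 49.7 |
| Wednesday's | 15.0 | 5.0 | 46.5 |
| Wednesday's | 25.0 | 6.3 | 44.8 |
| Wednesday's | 40.0 | 10.4 | 39.8 |
| Wednesday's | 60.0 | 12.6 | 38.7 |
| Wednesday's | 120 | 19.6 | 33.9 |

(scatter of a reading: 1 percentage point)

- coupling partner is single-handed; left-handed substrate and right-handed substrate are mirror images of each other, charged as a racemate, each of them at the stated concentration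
- the handed part of coupling partner does not stay in what it makes, so the products of the two hands are mirror images too

- the flasks by amount of left-handed product, in percent of the left-handed substrate and right-handed substrate together charged, highest first, at 3.0 h (dusk / dawn / spring / winter / midnight / autumn)
- the amount of left-handed product, in percent of the left-handed substrate and right-handed substrate together charged of the flask you put first, at 3.0 h
- the amount of left-handed product, in percent of the left-handed substrate and right-handed substrate together charged of the flask you put last, at 3.0 h

Monday's and Wednesday's runs hold the same coupling partner, 0.22 M, but 0.067 M and 0.20 M of each substrate. At 40.0 min they read 8.0% and 10.4% of left-handed product, a gap of 2.4 percentage points between readings that each scatter by 1 point. So I take the fraction of left-handed substrate converted per minute as independent of the substrate charge, which is pseudo-first-order behaviour. Left-handed substrate is half of what is charged, so the mean of those readings says 18.4% of it has gone, and the logarithm gives a constant of 0.00508 min⁻¹ at 0.22 M.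

Both runs hold one partner charge, so I assume that this constant is proportional to the partner. That gives 0.240 M as the crossing charge, the amount of coupling partner at which the lifetime of left-handed substrate equals the reaction time. My curve is then the left-handed share times one minus the exponential of minus charge over crossing charge. It climbs nearly in step with the charge below the crossing and flattens above it, so my order simply follows the partner charge. It gives 45.9% for dawn and 11.1% for winter. The curve holds the partner at its charge, but in winter the partner is the limiting reagent, 0.0600 M against 0.200 M of substrate in both hands, so I expect winter to fall below that figure.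

The forecast gives dawn > dusk > spring > midnight > autumn > winter, with 46% and 9.3% at the ends, holding that “left product rises steadily with partner”.

The flasks give dawn > dusk > spring > midnight > autumn > winter, with 49.9% in dawn and 8.90% in winter.

    coupling partner + left-handed substrate → left-handed product (k = 4.60 × 10⁻⁴ M⁻¹ s⁻¹)
    coupling partner + right-handed substrate → right-handed product (k = 1.70 × 10⁻⁴ M⁻¹ s⁻¹)
    left-handed substrate ⇌ right-handed substrate (k = 1.30 × 10⁻⁴ s⁻¹)
    coupling partner → decomposition product (k = 1.40 × 10⁻⁷ s⁻¹)
    coupling partner → decomposed reagent (k = 2.80 × 10⁻⁵ s⁻¹)

The neighbouring flask is winter with 0.24 M of coupling partner, which is 1.000 crossing charges, so it stands at the crossing and my curve gives it 31.6%. That flask yields 29.3% of left-handed product and 12.1% of right-handed product, and the left-handed figure is 3.29 times winter's for a partner charge 4.00 times as large. At the end it still holds 54% of its left-handed substrate and 45% of its coupling partner.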